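**Retrosynthetic overview**

- The target comes from its dimethyl ester 12-acetate by hydrolysis. The last ring-forming event is a BF3-triggered opening of a terminal (S)-2,2-dimethyloxirane by a 1,1-disubstituted alkene (C4–C5 bond), with capture of the C10 cation by the C3 oxygen. This closes both rings of the 7-oxabicyclo[2.2.1]heptane on the complete C25 skeleton, mirroring an oxidosqualene-type ring A closure followed by 3-O→C10 etherification.
- The epoxide comes from Shi epoxidation of a tetraene. Ring C of the tetraene is closed by allylcuprate conjugate addition to an ynoate and aldol closure onto the ring D ketone (C9–C19 and C8–C14 bonds), then dehydration to the C8=C9/C14=C15 dienoate.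
- The ynoate–ketone comes from a reductive aldol of a 2-methylidenecyclopentanone with but-3-ynal (C13 quaternary centre, C12 carbinol), then alkyne methoxycarbonylation.
- The methylidene ketone comes from a Cu-catalysed asymmetric methyl addition (C17) to a 3-substituted cyclopentenone, itself from a Rh-catalysed asymmetric alkenyl addition to methyl crotonate (C20).
- Ring order: D (from cyclopentenylboronic acid) → C → carbocyclic ring A together with its oxygen bridge, last.

Assumption: the labels C3, C10, C12, C13, C14, C17, C19, C20 are lanostane-type position labels for the target's carbons (ether bridgeheads C3/C10, linker C19, carbinol C12, quaternary C13/C17, side-chain methine C20); the target is 3S,10S,12R,13S,17S,20R.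

**Route**

Step 1
Reactants: 1 cyclopent-1-en-1-ylboronic acid; 2 methyl (E)-but-2-enoate
Product: 3 methyl (3R)-3-(cyclopent-1-en-1-yl)butanoate
Conditions: Rh(acac)(C2H4)2 (3 mol%), (S)-BINAP (3.3 mol%), 1 (2.5 equiv), dioxane/H2O 10:1, 100 °C
Reagents that add atoms: none
Why: Hayashi–Miyaura rhodium-catalysed asymmetric 1,4-addition, in which the alkenyl–rhodium/(S)-BINAP species adds to the Re face of C3 of the (E)-enoate and so sets C20 as R.

Step 2
Reactants: 3 methyl (3R)-3-(cyclopent-1-en-1-yl)butanoate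
Product: 5 methyl (3R)-3-(3-oxocyclopent-1-en-1-yl)butanoate, via allylic tert-butyl peroxide 4 (not isolated)
Conditions: Rh2(C6H10NO)4 [dirhodium tetrakis(caprolactamate)] (1 mol%), t-BuOOH (70% in water, 5 equiv), CH2Cl2, rt
Reagents that add atoms: tert-butyl hydroperoxide, CC(C)(C)OO
Why: Doyle-type allylic C–H oxidation, in which hydrogen abstraction at the least hindered ring CH2 next to the vinylic CH and collapse of the mixed peroxide give the 3-substituted enone and leave C20 untouched.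

Step 3
Reactants: 5 methyl (3R)-3-(3-oxocyclopent-1-en-1-yl)butanoate
Product: 7 methyl (3R)-3-[(1S)-1-methyl-3-(trimethylsilyloxy)cyclopent-2-en-1-yl]butanoate, via dimethylaluminium enolate 6 (not isolated)
Conditions: AlMe3 (1.5 equiv), copper thiophene-2-carboxylate (5 mol%), enantiopure SimplePhos ligand Ph2PN[CH(Me)Ph]2 (10 mol%, enantiomer matched to Re-face delivery), Et2O, −30 °C; then TMSOTf (2 equiv), THF, 0 °C; non-aqueous work-up
Reagents that add atoms: trimethylaluminium, C[Al](C)C; trimethylsilyl triflate, C[Si](C)(C)OS(=O)(=O)C(F)(F)F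
Why: Copper-catalysed asymmetric conjugate addition of AlMe3 to a β-substituted cyclopentenone creates the C17 quaternary centre (methyl to the Re face of the β-carbon under ligand control, giving S), and O-silylation of the aluminium enolate locks the enolate regiochemistry at C13.

Step 4
Reactants: 7 methyl (3R)-3-[(1S)-1-methyl-3-(trimethylsilyloxy)cyclopent-2-en-1-yl]butanoate
Product: 10 methyl (3R)-3-[(1S)-1-methyl-2-methylidene-3-oxocyclopentyl]butanoate, via Mannich base 8 (not isolated), via trimethylammonium iodide 9 (not isolated)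
Conditions: Eschenmoser's salt (dimethylmethylideneammonium iodide, 1.5 equiv), CH2Cl2, rt; MeI, THF; then sat. aq. NaHCO3/CH2Cl2, rt
Reagents that add atoms: Eschenmoser's salt, C=[N+](C)C.[I-]
Why: Mannich reaction of the regiodefined silyl enol ether followed by N-methylation and base-induced β-elimination gives the exocyclic enone, with C13 becoming sp2 so no stereocentre is at stake.

Step 5
Reactants: 11 but-3-yn-1-ol
Product: 12 but-3-ynal
Conditions: Dess–Martin periodinane (1.1 equiv), CH2Cl2, 0 °C → rt; cold filtered solution used at once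
Reagents that add atoms: none
Why: Dess–Martin oxidation under neutral conditions gives the sensitive β,γ-alkynyl aldehyde without isomerisation to the allenal.

Step 6
Reactants: 10 methyl (3R)-3-[(1S)-1-methyl-2-methylidene-3-oxocyclopentyl]butanoate; 12 but-3-ynal
Product: 15 methyl (3R)-3-[(1S,2R)-2-[(1R)-1-acetoxybut-3-yn-1-yl]-1,2-dimethyl-3-oxocyclopentyl]butanoate, via lithium enolate 13 (not isolated), via lithium aldolate 14 (not isolated)
Conditions: LiBH(s-Bu)3 (L-Selectride, 1.05 equiv), THF, −78 °C; 12 (2 equiv), −78 °C; then Ac2O (3 equiv), DMAP (cat.), −78 → 0 °C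
Reagents that add atoms: acetic anhydride, CC(=O)OC(C)=O
Why: Reductive aldol reaction, in which 1,4-hydride delivery gives the tetrasubstituted C13 enolate regiospecifically and a Zimmerman–Traxler chair on the face anti to the larger C17 side chain sets C13 (methyl cis to the side chain) and C12 (oxygen anti to the 13-methyl), while in-flask acetylation blocks retro-aldol.

Step 7
Reactants: 15 methyl (3R)-3-[(1S,2R)-2-[(1R)-1-acetoxybut-3-yn-1-yl]-1,2-dimethyl-3-oxocyclopentyl]butanoate
Product: 16 methyl (3R)-3-[(1S,2R)-2-[(1R)-1-acetoxy-5-methoxy-5-oxopent-3-yn-1-yl]-1,2-dimethyl-3-oxocyclopentyl]butanoate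
Conditions: PdCl2 (5 mol%), CuCl2 (2.2 equiv), NaOAc (2.2 equiv), CO (1 atm), MeOH, rt
Reagents that add atoms: carbon monoxide, [C-]#[O+]; methanol, CO
Why: Tsuji oxidative methoxycarbonylation of the terminal alkyne (alkynylpalladium, CO insertion, methanolysis, CuCl2 reoxidation) is neutral enough for the ketone, acetate and ester, and touches no stereocentre.

Step 8
Reactants: 17 2-methylprop-2-en-1-ol; 18 1-bromo-3-methylbut-2-ene
Product: 20 6-methyl-2-methylidenehept-5-en-1-ol, via dilithio dianion 19 (not isolated)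
Conditions: n-BuLi (2.2 equiv), TMEDA, Et2O/hexane, 0 °C → rt; then 18, −78 °C → rt
Reagents that add atoms: none
Why: Alkoxide-directed allylic lithiation gives the methallyl alcohol dianion, whose carbanion is alkylated by prenyl bromide in an SN2 reaction.

Step 9
Reactants: 20 6-methyl-2-methylidenehept-5-en-1-ol
Product: 22 2-(chloromethyl)-6-methylhepta-1,5-diene, via allylic mesylate 21 (not isolated)
Conditions: MsCl, 2,4,6-collidine, LiCl, DMF, 0 °C
Reagents that add atoms: lithium chloride, [Li+].[Cl-]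
Why: Collington–Meyers chlorination (mesylation, then chloride displacement) converts the allylic alcohol cleanly, and the 2-substituted allyl unit is symmetric so transposition is irrelevant.

Step 10
Reactants: 22 2-(chloromethyl)-6-methylhepta-1,5-diene; 16 methyl (3R)-3-[(1S,2R)-2-[(1R)-1-acetoxy-5-methoxy-5-oxopent-3-yn-1-yl]-1,2-dimethyl-3-oxocyclopentyl]butanoate
Product: 26 methyl (3R)-3-[(1S,7R,7aR)-7-acetoxy-3a-hydroxy-4-(methoxycarbonyl)-1,7a-dimethyl-5-(6-methyl-2-methylidenehept-5-en-1-yl)-2,3,3a,6,7,7a-hexahydro-1H-inden-1-yl]butanoate (3a-epimers), via allylmagnesium chloride 23 (not isolated), via magnesium diallylcuprate 24 (not isolated), via magnesium allenolate 25 (not isolated)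
Conditions: 22 (2.5 equiv), Mg, THF, 0 °C; CuBr·SMe2 (1.25 equiv), −78 °C; 16, −78 → −20 °C; aq. NH4Cl
Reagents that add atoms: none
Why: Proposed new method: the allylcuprate adds to the ynoate β-carbon (C9–C19 bond), the α-metallo enoate equilibrates through the linear allenolate on warming, and its α-carbon attacks the neighbouring ring D ketone to close ring C with the tetrasubstituted C8=C9 alkene in the ring (the C14 carbinol configuration is irrelevant), the closest known reactions being cuprate conjugate addition to alkynoates and Michael-initiated ring closures such as halo-aldol cyclisations of ynoates onto tethered ketones.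

Step 11
Reactants: 26 the ring C hydroxy ester from step 10
Product: 28 methyl (3R)-3-[(1S,7R,7aS)-7-acetoxy-4-(methoxycarbonyl)-1,7a-dimethyl-5-(6-methyl-2-methylidenehept-5-en-1-yl)-2,6,7,7a-tetrahydro-1H-inden-1-yl]butanoate, via sulfamate ester 27 (not isolated)
Conditions: Burgess reagent (2 equiv), toluene, 60 °C
Reagents that add atoms: none
Why: Burgess syn-elimination of the tertiary allylic alcohol can only use the C15 hydrogens (C13 is quaternary, C8 is sp2), so it gives the C14=C15 alkene of the cross-conjugated dienoate regiospecifically.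

Step 12
Reactants: 28 the tetraene diester acetate from step 11
Product: 29 methyl (3R)-3-[(1S,7R,7aS)-7-acetoxy-5-{4-[(2S)-3,3-dimethyloxiran-2-yl]-2-methylidenebutyl}-4-(methoxycarbonyl)-1,7a-dimethyl-2,6,7,7a-tetrahydro-1H-inden-1-yl]butanoate
Conditions: L-fructose-derived enantiomer of the Shi ketone (0.3 equiv), Oxone (2KHSO5·KHSO4·K2SO4, 1.4 equiv KHSO5), K2CO3, Bu4NHSO4, MeCN/dimethoxymethane/aq. Na2B4O7 buffer (pH 10.5), 0 °C
Reagents that add atoms: potassium peroxymonosulfate (Oxone), [K+].[O-]S(=O)(=O)OO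
Why: Shi asymmetric epoxidation, in which the chiral dioxirane attacks only the most electron-rich trisubstituted alkene through the spiro transition state and the L-series ketone gives the (S)-epoxide at C3.

Step 13
Reactants: 29 the (S)-epoxy triene from step 12
Product: 31 methyl (3R)-3-[(1S,7R,7aS)-7-acetoxy-5-{[(1S,4S)-3,3-dimethyl-7-oxabicyclo[2.2.1]heptan-1-yl]methyl}-4-(methoxycarbonyl)-1,7a-dimethyl-2,6,7,7a-tetrahydro-1H-inden-1-yl]butanoate, via C10 cation 30 (not isolated)
Conditions: BF3·OEt2 (0.3 equiv), CH2Cl2, −78 °C, 20 min; Et3N quench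
Reagents that add atoms: none
Why: Epoxide-initiated cation–olefin cyclisation of the geraniolene-oxide type, in which BF3 opens the epoxide at its tertiary carbon, the =CH2 terminus attacks it (C4–C5 bond) and the tertiary C10 cation is captured through a boat by the C3 oxygen with retention at C3, so the (S)-epoxide alone fixes both bridgeheads as 3S,10S.

Step 14
Reactants: 31 the oxabicyclic diester acetate from step 13
Product: 33 (3R)-3-[(1S,7R,7aS)-4-carboxy-5-{[(1S,4S)-3,3-dimethyl-7-oxabicyclo[2.2.1]heptan-1-yl]methyl}-7-hydroxy-1,7a-dimethyl-2,6,7,7a-tetrahydro-1H-inden-1-yl]butanoic acid, via dilithium dicarboxylate 32 (not isolated)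
Conditions: LiOH (10 equiv), THF/MeOH/H2O 2:1:1, 50 °C; then aq. HCl (1 mol/L) to pH 3, 0 °C
Reagents that add atoms: lithium hydroxide, [Li+].[OH-]
Why: Acyl-oxygen saponification of both methyl esters and the acetate, with no epimerisable centre α to a carbonyl and the tertiary ether stable to base and to brief mild acid.

**Compound list**

1 | cyclopent-1-en-1-ylboronic acid | OB(O)C1=CCCC1 | starting material
2 | methyl (E)-but-2-enoate | C/C=C/C(=O)OC | starting material
3 | methyl (3R)-3-(cyclopent-1-en-1-yl)butanoate | C[C@H](CC(=O)OC)C1=CCCC1 | intermediate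
4 | methyl (3R)-3-[3-(tert-butylperoxy)cyclopent-1-en-1-yl]butanoate | C[C@H](CC(=O)OC)C1=CC(OOC(C)(C)C)CC1 | intermediate
5 | methyl (3R)-3-(3-oxocyclopent-1-en-1-yl)butanoate | C[C@H](CC(=O)OC)C1=CC(=O)CC1 | intermediate
6 | dimethylaluminium enolate of the methyl adduct | C[C@H](CC(=O)OC)[C@]1(C)CCC(O[Al](C)C)=C1 | intermediate
7 | methyl (3R)-3-[(1S)-1-methyl-3-(trimethylsilyloxy)cyclopent-2-en-1-yl]butanoate | C[C@H](CC(=O)OC)[C@]1(C)CCC(O[Si](C)(C)C)=C1 | intermediate
8 | methyl (3R)-3-[(1S)-2-(dimethylaminomethyl)-1-methyl-3-oxocyclopentyl]butanoate | C[C@H](CC(=O)OC)[C@]1(C)CCC(=O)C1CN(C)C | intermediate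
9 | N-methyl ammonium iodide of 8 | C[C@H](CC(=O)OC)[C@]1(C)CCC(=O)C1C[N+](C)(C)C.[I-] | intermediate
10 | methyl (3R)-3-[(1S)-1-methyl-2-methylidene-3-oxocyclopentyl]butanoate | C[C@H](CC(=O)OC)[C@]1(C)CCC(=O)C1=C | intermediate
11 | but-3-yn-1-ol | C#CCCO | starting material
12 | but-3-ynal | C#CCC=O | intermediate
13 | lithium enolate from 10 | C[C@H](CC(=O)OC)[C@]1(C)CCC(O[Li])=C1C | intermediate
14 | lithium aldolate | C[C@H](CC(=O)OC)[C@]1(C)CCC(=O)[C@@]1(C)[C@H](O[Li])CC#C | intermediate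
15 | methyl (3R)-3-[(1S,2R)-2-[(1R)-1-acetoxybut-3-yn-1-yl]-1,2-dimethyl-3-oxocyclopentyl]butanoate | C[C@H](CC(=O)OC)[C@]1(C)CCC(=O)[C@@]1(C)[C@H](OC(C)=O)CC#C | intermediate
16 | methyl (3R)-3-[(1S,2R)-2-[(1R)-1-acetoxy-5-methoxy-5-oxopent-3-yn-1-yl]-1,2-dimethyl-3-oxocyclopentyl]butanoate | C[C@H](CC(=O)OC)[C@]1(C)CCC(=O)[C@@]1(C)[C@H](OC(C)=O)CC#CC(=O)OC | intermediate
17 | 2-methylprop-2-en-1-ol | C=C(C)CO | starting material
18 | 1-bromo-3-methylbut-2-ene | CC(C)=CCBr | starting material
19 | dilithio dianion of 17 | [Li]CC(=C)CO[Li] | intermediate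
20 | 6-methyl-2-methylidenehept-5-en-1-ol | C=C(CO)CCC=C(C)C | intermediate
21 | 6-methyl-2-methylidenehept-5-en-1-yl methanesulfonate | C=C(COS(C)(=O)=O)CCC=C(C)C | intermediate
22 | 2-(chloromethyl)-6-methylhepta-1,5-diene | C=C(CCl)CCC=C(C)C | intermediate
23 | (6-methyl-2-methylidenehept-5-en-1-yl)magnesium chloride | C=C(C[Mg]Cl)CCC=C(C)C | intermediate
24 | chloromagnesium bis(6-methyl-2-methylidenehept-5-en-1-yl)cuprate | C=C(C[Cu-]CC(=C)CCC=C(C)C)CCC=C(C)C.[Mg+]Cl | intermediate
25 | magnesium allenolate after conjugate addition | C[C@H](CC(=O)OC)[C@]1(C)CCC(=O)[C@@]1(C)[C@H](OC(C)=O)CC(CC(=C)CCC=C(C)C)=C=C(OC)O[Mg]Cl | intermediate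
26 | methyl (3R)-3-[(1S,7R,7aR)-7-acetoxy-3a-hydroxy-4-(methoxycarbonyl)-1,7a-dimethyl-5-(6-methyl-2-methylidenehept-5-en-1-yl)-2,3,3a,6,7,7a-hexahydro-1H-inden-1-yl]butanoate (3a-epimers) | C[C@H](CC(=O)OC)[C@]1(C)CCC2(O)C(C(=O)OC)=C(CC(=C)CCC=C(C)C)C[C@@H](OC(C)=O)[C@]21C | intermediate
27 | triethylammonium N-(methoxycarbonyl)sulfamate ester of 26 | C[C@H](CC(=O)OC)[C@]1(C)CCC2(OS(=O)(=O)[N-]C(=O)OC)C(C(=O)OC)=C(CC(=C)CCC=C(C)C)C[C@@H](OC(C)=O)[C@]21C.CC[NH+](CC)CC | intermediate
28 | methyl (3R)-3-[(1S,7R,7aS)-7-acetoxy-4-(methoxycarbonyl)-1,7a-dimethyl-5-(6-methyl-2-methylidenehept-5-en-1-yl)-2,6,7,7a-tetrahydro-1H-inden-1-yl]butanoate | C[C@H](CC(=O)OC)[C@]1(C)CC=C2C(C(=O)OC)=C(CC(=C)CCC=C(C)C)C[C@@H](OC(C)=O)[C@]21C | intermediate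
29 | methyl (3R)-3-[(1S,7R,7aS)-7-acetoxy-5-{4-[(2S)-3,3-dimethyloxiran-2-yl]-2-methylidenebutyl}-4-(methoxycarbonyl)-1,7a-dimethyl-2,6,7,7a-tetrahydro-1H-inden-1-yl]butanoate | C[C@H](CC(=O)OC)[C@]1(C)CC=C2C(C(=O)OC)=C(CC(=C)CC[C@@H]3OC3(C)C)C[C@@H](OC(C)=O)[C@]21C | intermediate
30 | C10 cyclohexyl cation with C3 trifluoroborato-oxy group | C[C@H](CC(=O)OC)[C@]1(C)CC=C2C(C(=O)OC)=C(C[C+]3CC[C@H](O[B-](F)(F)F)C(C)(C)C3)C[C@@H](OC(C)=O)[C@]21C | intermediate
31 | methyl (3R)-3-[(1S,7R,7aS)-7-acetoxy-5-{[(1S,4S)-3,3-dimethyl-7-oxabicyclo[2.2.1]heptan-1-yl]methyl}-4-(methoxycarbonyl)-1,7a-dimethyl-2,6,7,7a-tetrahydro-1H-inden-1-yl]butanoate | C[C@H](CC(=O)OC)[C@]1(C)CC=C2C(C(=O)OC)=C(C[C@]34CC[C@H](O3)C(C)(C)C4)C[C@@H](OC(C)=O)[C@]21C | intermediate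
32 | dilithium dicarboxylate of 33 | C[C@H](CC(=O)[O-])[C@]1(C)CC=C2C(C(=O)[O-])=C(C[C@]34CC[C@H](O3)C(C)(C)C4)C[C@@H](O)[C@]21C.[Li+].[Li+] | intermediate
33 | (3R)-3-[(1S,7R,7aS)-4-carboxy-5-{[(1S,4S)-3,3-dimethyl-7-oxabicyclo[2.2.1]heptan-1-yl]methyl}-7-hydroxy-1,7a-dimethyl-2,6,7,7a-tetrahydro-1H-inden-1-yl]butanoic acid (CNP0085464.1) | C[C@H](CC(=O)O)[C@]1(C)CC=C2C(C(=O)O)=C(C[C@]34CC[C@H](O3)C(C)(C)C4)C[C@@H](O)[C@]21C | target

**Totals**

Total step count: 14. Longest linear sequence: 11 (steps 1, 2, 3, 4, 6, 7, 10, 11, 12, 13, 14); step 5 and steps 8–9 are short side branches.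

**Steps most likely to fail, with fallbacks**

Step 13 (late cationic ring A/ether closure). The C10 cation can lose a C19 proton to give a conjugated triene, can be intercepted by the neighbouring C8 ester carbonyl (δ-lactone after work-up), or the epoxide can rearrange to a ketone. Fallback: starting from 29, the C–C and C–O bonds are made separately. Cp2TiCl (from Cp2TiCl2 and Mn dust, THF, rt) opens the epoxide homolytically and the tertiary radical closes 6-endo onto the =CH2 terminus, giving the ring A cyclohexenol methyl (3R)-3-[(1S,7R,7aS)-7-acetoxy-5-{[(4S)-4-hydroxy-5,5-dimethylcyclohex-1-en-1-yl]methyl}-4-(methoxycarbonyl)-1,7a-dimethyl-2,6,7,7a-tetrahydro-1H-inden-1-yl]butanoate F1 (ring double-bond isomers converge). Intramolecular oxymercuration–demercuration (Hg(O2CCF3)2, THF, 0 °C; NaBH4, aq. NaOH) then adds the C3 hydroxyl to C10 and returns to the route at 31.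

Step 10 (cuprate addition/aldol ring C closure). The allylcopper reagent may attack the ketone directly, or the allenolate may be protonated instead of closing onto the hindered ketone. Fallback: starting from 16 and 22, ring closure and fragment union are separated. Pyrrolidine addition to the ynoate and mild aqueous acid give the β-keto ester methyl (3R)-3-[(1S,2R)-2-[(1R)-1-acetoxy-5-methoxy-3,5-dioxopentyl]-1,2-dimethyl-3-oxocyclopentyl]butanoate F2. TiCl4/pyridine Knoevenagel condensation onto the ring ketone gives the bicyclic alkylidene β-keto ester methyl (3R)-3-[(1S,7R,7aS)-7-acetoxy-4-(methoxycarbonyl)-1,7a-dimethyl-5-oxo-1,2,3,5,6,7-hexahydro-7aH-inden-1-yl]butanoate F3. γ-Deprotonation and O-triflation (NaH, PhNTf2, THF, 0 °C) give the dienyl triflate methyl (3R)-3-[(1S,7R,7aS)-7-acetoxy-4-(methoxycarbonyl)-1,7a-dimethyl-5-(trifluoromethylsulfonyloxy)-2,6,7,7a-tetrahydro-1H-inden-1-yl]butanoate F4. In parallel 22 and Bu3SnLi give tributyl(6-methyl-2-methylidenehept-5-en-1-yl)stannane F5. Stille coupling of F4 and F5 (Pd(PPh3)4, LiCl, CuI, DMF, 60 °C) returns to the route at 28.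

Step 6 (reductive aldol that builds the C13 quaternary centre next to C17). The hindered tetrasubstituted enolate may react slowly, but-3-ynal is enolisable and fragile, and the diastereoselectivity may be moderate. Fallback: starting from 10, the C12–C13 bond is made with formaldehyde and the C11–C12 bond by propargylation. L-Selectride then monomeric formaldehyde (THF, −78 °C) gives methyl (3R)-3-[(1S,2R)-2-(hydroxymethyl)-1,2-dimethyl-3-oxocyclopentyl]butanoate F6. Dess–Martin oxidation gives methyl (3R)-3-[(1S,2R)-2-formyl-1,2-dimethyl-3-oxocyclopentyl]butanoate F7. Zinc-mediated Barbier propargylation (propargyl bromide, Zn, THF/aq. NH4Cl), with the zinc chelated between aldehyde and ketone and attack from the methyl face, gives methyl (3R)-3-[(1S,2R)-2-[(1R)-1-hydroxybut-3-yn-1-yl]-1,2-dimethyl-3-oxocyclopentyl]butanoate F8. Acetylation (Ac2O, DMAP) returns to the route at 15.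

**Further compounds**

F1 | step 13 | methyl (3R)-3-[(1S,7R,7aS)-7-acetoxy-5-{[(4S)-4-hydroxy-5,5-dimethylcyclohex-1-en-1-yl]methyl}-4-(methoxycarbonyl)-1,7a-dimethyl-2,6,7,7a-tetrahydro-1H-inden-1-yl]butanoate | C[C@H](CC(=O)OC)[C@]1(C)CC=C2C(C(=O)OC)=C(CC3=CC[C@H](O)C(C)(C)C3)C[C@@H](OC(C)=O)[C@]21C
F2 | step 10 | methyl (3R)-3-[(1S,2R)-2-[(1R)-1-acetoxy-5-methoxy-3,5-dioxopentyl]-1,2-dimethyl-3-oxocyclopentyl]butanoate | C[C@H](CC(=O)OC)[C@]1(C)CCC(=O)[C@@]1(C)[C@H](OC(C)=O)CC(=O)CC(=O)OC
F3 | step 10 | methyl (3R)-3-[(1S,7R,7aS)-7-acetoxy-4-(methoxycarbonyl)-1,7a-dimethyl-5-oxo-1,2,3,5,6,7-hexahydro-7aH-inden-1-yl]butanoate | C[C@H](CC(=O)OC)[C@]1(C)CCC2=C(C(=O)OC)C(=O)C[C@@H](OC(C)=O)[C@]21C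
F4 | step 10 | methyl (3R)-3-[(1S,7R,7aS)-7-acetoxy-4-(methoxycarbonyl)-1,7a-dimethyl-5-(trifluoromethylsulfonyloxy)-2,6,7,7a-tetrahydro-1H-inden-1-yl]butanoate | C[C@H](CC(=O)OC)[C@]1(C)CC=C2C(C(=O)OC)=C(OS(=O)(=O)C(F)(F)F)C[C@@H](OC(C)=O)[C@]21C
F5 | step 10 | tributyl(6-methyl-2-methylidenehept-5-en-1-yl)stannane | C=C(C[Sn](CCCC)(CCCC)CCCC)CCC=C(C)C
F6 | step 6 | methyl (3R)-3-[(1S,2R)-2-(hydroxymethyl)-1,2-dimethyl-3-oxocyclopentyl]butanoate | C[C@H](CC(=O)OC)[C@]1(C)CCC(=O)[C@@]1(C)CO
F7 | step 6 | methyl (3R)-3-[(1S,2R)-2-formyl-1,2-dimethyl-3-oxocyclopentyl]butanoate | C[C@H](CC(=O)OC)[C@]1(C)CCC(=O)[C@@]1(C)C=O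
F8 | step 6 | methyl (3R)-3-[(1S,2R)-2-[(1R)-1-hydroxybut-3-yn-1-yl]-1,2-dimethyl-3-oxocyclopentyl]butanoate | C[C@H](CC(=O)OC)[C@]1(C)CCC(=O)[C@@]1(C)[C@H](O)CC#C
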